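Both prenyl groups are disconnected between the benzylic CH2 and the vinylic CH. On ring A these CH2 carbons sit on C3 and C5, each beside a free hydroxyl (C2-OH, C6-OH), which is the pattern of an ortho-quinone methide; C3 and C5 are also the only unsubstituted carbons of ring A. The precursor is therefore the 3,5-bis(dimethylaminomethyl)-2,6-dihydroxy-4-methoxybenzophenone with the ring B phenol silylated. After N-methylation, excess 2-methylprop-1-enylmagnesium bromide should trigger two eliminations of trimethylamine and two conjugate additions, creating both benzylic–vinylic C–C bonds in one operation; desilylation then gives the target.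

Key step: step 7

Remark: ring A is numbered from the carbon that carries the ketone (C1; ketone carbon C7), and ring B is the 3-oxygenated phenyl ring. Steps 6 and 7 each build two equivalents of their second reactant (9 and 11) into the product; the second equivalent is entered under the reagents that add atoms. In step 7 the Grignard reagent meets the bis(trimethylammonium) diiodide made in the same flask; four equivalents are consumed, two as base and two as nucleophile.

Step 1
Reactants: 1 5-methoxybenzene-1,3-diol
Product: 2 1-methoxy-3,5-bis(methoxymethoxy)benzene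
Conditions: NaH (2.4 equiv), MOMCl (2.4 equiv), DMF, 0 °C → rt
Reagents that add atoms: chloromethyl methyl ether (MOMCl, two equivalents incorporated), COCCl
Why: Williamson-type O-alkylation of the sodium phenoxides with the reactive α-chloro ether should protect both hydroxyls as MOM ethers, which later direct the ortho-lithiation.

Step 2
Reactants: 3 3-hydroxybenzaldehyde
Product: 4 3-(triisopropylsilyloxy)benzaldehyde
Conditions: TIPSCl, imidazole, DMF, rt
Reagents that add atoms: chlorotriisopropylsilane (TIPSCl), CC(C)[Si](Cl)(C(C)C)C(C)C
Why: Imidazole-promoted silylation of the phenol (silyl ether formation) masks the ring B hydroxyl with a bulky group that should tolerate organolithium, dilute acid and Grignard conditions.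

Step 3
Reactants: 2 1-methoxy-3,5-bis(methoxymethoxy)benzene, 4 3-(triisopropylsilyloxy)benzaldehyde
Product: 6 rac-[4-methoxy-2,6-bis(methoxymethoxy)phenyl][3-(triisopropylsilyloxy)phenyl]methanol, via aryllithium 5 (not isolated)
Conditions: n-BuLi, THF, 0 °C; then 4, −78 °C → rt; aq. NH4Cl
Reagents that add atoms: none
Why: Directed ortho-metalation should occur at the carbon flanked by both chelating OCH2OCH3 groups (the carbons next to OMe have only one such neighbour), and the aryllithium then adds 1,2 to the non-enolisable aldehyde, the carbinol centre forming without control as a racemate that step 4 erases.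

Step 4
Reactants: 6 rac-[4-methoxy-2,6-bis(methoxymethoxy)phenyl][3-(triisopropylsilyloxy)phenyl]methanol
Product: 7 [4-methoxy-2,6-bis(methoxymethoxy)phenyl][3-(triisopropylsilyloxy)phenyl]methanone
Conditions: Dess–Martin periodinane, CH2Cl2, rt
Reagents that add atoms: none
Why: Dess–Martin oxidation of a doubly benzylic secondary alcohol is fast and mild enough to leave the acetal and silyl ethers untouched.

Step 5
Reactants: 7 [4-methoxy-2,6-bis(methoxymethoxy)phenyl][3-(triisopropylsilyloxy)phenyl]methanone
Product: 8 (2,6-dihydroxy-4-methoxyphenyl)[3-(triisopropylsilyloxy)phenyl]methanone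
Conditions: 2 M HCl, MeOH/THF, rt → 40 °C
Reagents that add atoms: none
Why: Acid-catalysed transacetalisation to methanol cleaves the two MOM ethers ortho to the ketone, while the aryl triisopropylsilyl ether, which resists acid far better than base, should stay in place.

Step 6
Reactants: 8 (2,6-dihydroxy-4-methoxyphenyl)[3-(triisopropylsilyloxy)phenyl]methanone, 9 dimethylmethyleneiminium iodide (two equivalents incorporated)
Product: 10 [3,5-bis(dimethylaminomethyl)-2,6-dihydroxy-4-methoxyphenyl][3-(triisopropylsilyloxy)phenyl]methanone
Conditions: 9 (2.5 equiv), Et3N (3 equiv), CH2Cl2, 0 °C → rt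
Reagents that add atoms: dimethylmethyleneiminium iodide (second equivalent of 9), C=[N+](C)C.[I-]
Why: Twofold Mannich aminomethylation (electrophilic aromatic substitution by the preformed iminium ion, one equivalent per position, the HI being taken up by Et3N) should take place at C3 and C5, the only free carbons of ring A and each ortho and para to a hydroxyl, while ring B, which has a single silyloxy donor and the deactivating acyl group, is far less nucleophilic and should not compete.

Step 7
Reactants: 10 [3,5-bis(dimethylaminomethyl)-2,6-dihydroxy-4-methoxyphenyl][3-(triisopropylsilyloxy)phenyl]methanone, 11 2-methylprop-1-enylmagnesium bromide (two equivalents incorporated)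
Product: 15 [2,6-dihydroxy-4-methoxy-3,5-bis(3-methylbut-2-enyl)phenyl][3-(triisopropylsilyloxy)phenyl]methanone, via bis(trimethylammonium) diiodide 12 (not isolated), via first ortho-quinone methide 13 (not isolated), via second ortho-quinone methide 14 (not isolated)
Conditions: MeI, THF, rt, then excess MeI removed in vacuo; 11 (6 equiv), THF, −78 °C → rt; aq. NH4Cl
Reagents that add atoms: 2-methylprop-1-enylmagnesium bromide (second equivalent of 11), CC(C)=C[Mg]Br
Why: Exhaustive N-methylation turns both aminomethyl arms into trimethylammonium leaving groups; the Grignard reagent first deprotonates the C2 and C6 hydroxyls, each magnesium phenoxide then expels trimethylamine from its ortho CH2 to give an ortho-quinone methide, and the alkenyl nucleophile adds to the exocyclic carbon in a 1,4-sense with rearomatisation, after which the sequence repeats on the other flank. The closest known reaction type is the generation of ortho-quinone methides from phenolic Mannich methiodides (or ortho-acyloxybenzyl precursors) under basic organometallic conditions followed by conjugate addition of alkyl or alkenyl Grignard reagents; here it is applied twice on one ring. No ring is closed and no stereocentre is formed, and the trisubstituted double bond arrives intact in the nucleophile, so olefin geometry is not an issue. The selectivity required is attack at the exocyclic CH2 instead of the ketone carbon C7, and it is secured by the two flanking magnesium phenoxides, which screen C7 and make it part of a vinylogous carboxylate of low electrophilicity, whereas the quinone methide is a strong Michael acceptor. Because aminomethylation placed exactly one carbon on C3 and one on C5, O-prenylation and geminal dialkylation, the usual side reactions of direct prenylation of acylphloroglucinols, cannot occur. An excess of the Grignard reagent keeps the stationary concentration of quinone methide low and so should suppress its capture by the phenoxide of another molecule.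

Step 8
Reactants: 15 [2,6-dihydroxy-4-methoxy-3,5-bis(3-methylbut-2-enyl)phenyl][3-(triisopropylsilyloxy)phenyl]methanone
Product: 16 [2,6-dihydroxy-4-methoxy-3,5-bis(3-methylbut-2-enyl)phenyl](3-hydroxyphenyl)methanone
Conditions: TBAF, AcOH, THF, 0 °C → rt
Reagents that add atoms: none
Why: Fluoride-mediated desilylation, driven by the strength of the Si–F bond and buffered with acetic acid, should free the ring B phenol without exposing the prenylated resorcinol core to strong base or to acid that could cyclise a prenyl group onto its neighbouring hydroxyl.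

Compound list
1 | 5-methoxybenzene-1,3-diol | COc1cc(O)cc(O)c1 | starting material
2 | 1-methoxy-3,5-bis(methoxymethoxy)benzene | COCOc1cc(OC)cc(OCOC)c1 | intermediate
3 | 3-hydroxybenzaldehyde | O=Cc1cccc(O)c1 | starting material
4 | 3-(triisopropylsilyloxy)benzaldehyde | O=Cc1cccc(O[Si](C(C)C)(C(C)C)C(C)C)c1 | intermediate
5 | [4-methoxy-2,6-bis(methoxymethoxy)phenyl]lithium (lithium on the carbon between the two MOM ethers) | [Li]c1c(OCOC)cc(OC)cc1OCOC | intermediate (not isolated)
6 | rac-[4-methoxy-2,6-bis(methoxymethoxy)phenyl][3-(triisopropylsilyloxy)phenyl]methanol (racemic carbinol; its only stereocentre is removed in step 4) | COCOc1cc(OC)cc(OCOC)c1C(O)c1cccc(O[Si](C(C)C)(C(C)C)C(C)C)c1 | intermediate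
7 | [4-methoxy-2,6-bis(methoxymethoxy)phenyl][3-(triisopropylsilyloxy)phenyl]methanone | COCOc1cc(OC)cc(OCOC)c1C(=O)c1cccc(O[Si](C(C)C)(C(C)C)C(C)C)c1 | intermediate
8 | (2,6-dihydroxy-4-methoxyphenyl)[3-(triisopropylsilyloxy)phenyl]methanone | COc1cc(O)c(C(=O)c2cccc(O[Si](C(C)C)(C(C)C)C(C)C)c2)c(O)c1 | intermediate
9 | dimethylmethyleneiminium iodide (Eschenmoser's salt) | C=[N+](C)C.[I-] | starting material
10 | [3,5-bis(dimethylaminomethyl)-2,6-dihydroxy-4-methoxyphenyl][3-(triisopropylsilyloxy)phenyl]methanone | COc1c(CN(C)C)c(O)c(C(=O)c2cccc(O[Si](C(C)C)(C(C)C)C(C)C)c2)c(O)c1CN(C)C | intermediate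
11 | 2-methylprop-1-enylmagnesium bromide (solution in THF) | CC(C)=C[Mg]Br | starting material
12 | [2,6-dihydroxy-4-methoxy-3,5-bis(trimethylammoniomethyl)phenyl][3-(triisopropylsilyloxy)phenyl]methanone diiodide | COc1c(C[N+](C)(C)C)c(O)c(C(=O)c2cccc(O[Si](C(C)C)(C(C)C)C(C)C)c2)c(O)c1C[N+](C)(C)C.[I-].[I-] | intermediate (not isolated)
13 | first ortho-quinone methide: ring A as a cyclohexadienone with the carbonyl at C2 and an exocyclic CH2 on C3, C6 as its bromomagnesium phenoxide, C5 still carrying CH2NMe3 iodide | C=C1C(=O)C(C(=O)c2cccc(O[Si](C(C)C)(C(C)C)C(C)C)c2)=C(O[Mg]Br)C(C[N+](C)(C)C)=C1OC.[I-] | intermediate (not isolated)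
14 | second ortho-quinone methide: carbonyl at C6 and exocyclic CH2 on C5, C3 already prenylated, C2 as its bromomagnesium phenoxide | C=C1C(=O)C(C(=O)c2cccc(O[Si](C(C)C)(C(C)C)C(C)C)c2)=C(O[Mg]Br)C(CC=C(C)C)=C1OC | intermediate (not isolated)
15 | [2,6-dihydroxy-4-methoxy-3,5-bis(3-methylbut-2-enyl)phenyl][3-(triisopropylsilyloxy)phenyl]methanone | COc1c(CC=C(C)C)c(O)c(C(=O)c2cccc(O[Si](C(C)C)(C(C)C)C(C)C)c2)c(O)c1CC=C(C)C | intermediate
16 | [2,6-dihydroxy-4-methoxy-3,5-bis(3-methylbut-2-enyl)phenyl](3-hydroxyphenyl)methanone (CNP0425861.0; no stereocentres) | COc1c(CC=C(C)C)c(O)c(C(=O)c2cccc(O)c2)c(O)c1CC=C(C)C | target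

Total step count: 8.
Longest linear sequence: 7 steps (steps 1, 3, 4, 5, 6, 7 and 8, from compound 1); step 2 is a one-step side branch.

Steps most likely to fail

1. Step 7. The quaternisation may be incomplete or accompanied by O-methylation. The sequence may also stall after the first elimination–addition cycle, the quinone methide may be captured by a phenoxide of a second molecule (oligomerisation), or the Grignard reagent may add to the ketone. The fallback sets out from 8 and returns at 15. Twofold O-allylation of 8 (allyl bromide, K2CO3, acetone, reflux) should give [2,6-bis(allyloxy)-4-methoxyphenyl][3-(triisopropylsilyloxy)phenyl]methanone F1. A double aromatic Claisen rearrangement (N,N-diethylaniline, 190 °C) can deliver the allyl groups only to C3 and C5, because C1 is blocked, and should give (3,5-diallyl-2,6-dihydroxy-4-methoxyphenyl)[3-(triisopropylsilyloxy)phenyl]methanone F2. Olefin cross-metathesis of F2 with excess 2-methylbut-2-ene (second-generation Grubbs catalyst, CH2Cl2, 40 °C) should then convert both allyl groups into prenyl groups and give 15.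

2. Step 3. Part of the metalation may take place at a carbon between a MOM ether and the methoxy group, which would lead to a regioisomeric benzhydrol. The fallback sets out from 4 and returns at 8. Commercial phloroglucinol (benzene-1,3,5-triol) is converted with NaH and MOMCl in DMF into 1,3,5-tris(methoxymethoxy)benzene F3, whose three ring hydrogens are equivalent. Lithiation (n-BuLi, THF, 0 °C) gives [2,4,6-tris(methoxymethoxy)phenyl]lithium F4, which adds to 4 to give rac-[2,4,6-tris(methoxymethoxy)phenyl][3-(triisopropylsilyloxy)phenyl]methanol F5. Dess–Martin oxidation gives [2,4,6-tris(methoxymethoxy)phenyl][3-(triisopropylsilyloxy)phenyl]methanone F6, and acidic methanolysis (HCl, MeOH/THF) gives (2,4,6-trihydroxyphenyl)[3-(triisopropylsilyloxy)phenyl]methanone F7. Methylation of the C4 hydroxyl, the most acidic one and the only one not chelated to the ketone, with one equivalent of Me2SO4 and K2CO3 in acetone should then give 8.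

3. Step 6. The aminomethylation may stop after the first arm, or the Mannich base may condense with unreacted arene to diarylmethanes. The fallback sets out from 8 and returns at 10. Twofold Rieche formylation of 8 (Cl2CHOMe, TiCl4, CH2Cl2, 0 °C) should give 4,6-dihydroxy-2-methoxy-5-[3-(triisopropylsilyloxy)benzoyl]benzene-1,3-dicarbaldehyde F8. Twofold reductive amination of F8 with dimethylamine (Me2NH, NaBH(OAc)3, 1,2-dichloroethane, rt) should then give 10.

Further compounds
F1 | step 7 | [2,6-bis(allyloxy)-4-methoxyphenyl][3-(triisopropylsilyloxy)phenyl]methanone | COc1cc(OCC=C)c(C(=O)c2cccc(O[Si](C(C)C)(C(C)C)C(C)C)c2)c(OCC=C)c1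
F2 | step 7 | (3,5-diallyl-2,6-dihydroxy-4-methoxyphenyl)[3-(triisopropylsilyloxy)phenyl]methanone | COc1c(CC=C)c(O)c(C(=O)c2cccc(O[Si](C(C)C)(C(C)C)C(C)C)c2)c(O)c1CC=C
F3 | step 3 | 1,3,5-tris(methoxymethoxy)benzene | COCOc1cc(OCOC)cc(OCOC)c1
F4 | step 3 | [2,4,6-tris(methoxymethoxy)phenyl]lithium | [Li]c1c(OCOC)cc(OCOC)cc1OCOC
F5 | step 3 | rac-[2,4,6-tris(methoxymethoxy)phenyl][3-(triisopropylsilyloxy)phenyl]methanol | COCOc1cc(OCOC)c(C(O)c2cccc(O[Si](C(C)C)(C(C)C)C(C)C)c2)c(OCOC)c1
F6 | step 3 | [2,4,6-tris(methoxymethoxy)phenyl][3-(triisopropylsilyloxy)phenyl]methanone | COCOc1cc(OCOC)c(C(=O)c2cccc(O[Si](C(C)C)(C(C)C)C(C)C)c2)c(OCOC)c1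
F7 | step 3 | (2,4,6-trihydroxyphenyl)[3-(triisopropylsilyloxy)phenyl]methanone | O=C(c1cccc(O[Si](C(C)C)(C(C)C)C(C)C)c1)c1c(O)cc(O)cc1O
F8 | step 6 | 4,6-dihydroxy-2-methoxy-5-[3-(triisopropylsilyloxy)benzoyl]benzene-1,3-dicarbaldehyde | COc1c(C=O)c(O)c(C(=O)c2cccc(O[Si](C(C)C)(C(C)C)C(C)C)c2)c(O)c1C=O
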